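**Retrosynthetic overview**
- The target is opened to an acyclic epoxy-ynal by one nickel-mediated [2+2+1] of alkyne, aldehyde and CO. The C6–C7 bond closes the ten-membered carbocycle, CO becomes C12, and the lactone C–O bond closes the butenolide in the same flask; C6 is set here.
- The epoxy-ynal comes from the primary alcohol, which comes from a Ni/Cr alkenylation (C1–C10 bond, C1 carbinol). The partners are a C1–C6 epoxy aldehyde and a C7–C14 Z-alkenyl iodide that already carries the tiglate and the acetate.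
- The epoxy aldehyde comes from geraniol (Sharpless epoxidation sets C4/C5, then ozonolysis). The alkenyl iodide comes from (Z)-3-iodobut-2-enal, propargyl acetate (asymmetric alkynylation sets C8) and tiglic acid; the 9Z geometry comes from trans-hydroalumination/iodination of but-2-yn-1-ol.
- Ring order: oxirane first (step 1), then carbocycle and butenolide together (step 9). No protecting groups are used.

Assumption: (R,R)-ProPhenol (step 5) and the (R)-oxazoline–sulfonamide chromium ligand (step 7) are taken to give the carbinol configurations written; both ligands exist as either enantiomer and the antipode is used if the first Mosher analysis shows the opposite sense.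

**Route**

Step 1
Reactants: 1 geraniol [(2E)-3,7-dimethylocta-2,6-dien-1-ol]
Product: 2 (2R,3R)-2,3-epoxygeraniol {[(2R,3R)-3-methyl-3-(4-methylpent-3-en-1-yl)oxiran-2-yl]methanol}
Conditions: Ti(OiPr)4 (5 mol %), D-(−)-diisopropyl tartrate (6 mol %), t-BuOOH (1.5 equiv), 4 Å MS, CH2Cl2, −20 °C
Reagents that add atoms: tert-butyl hydroperoxide CC(C)(C)OO
Why: Sharpless asymmetric epoxidation; the D-tartrate titanium complex delivers oxygen to the face of the E-allylic alcohol that gives the (2R,3R)-epoxide (C4 and C5 of the target), and the isolated 6,7-alkene does not react.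

Step 2
Reactants: 2 (2R,3R)-2,3-epoxygeraniol
Product: 4 hydroxy epoxy aldehyde 3-[(2R,3R)-3-(hydroxymethyl)-2-methyloxiran-2-yl]propanal, via secondary ozonide 3 (not isolated)
Conditions: O3, CH2Cl2, −78 °C; then PPh3, −78 °C → rt
Reagents that add atoms: ozone [O-][O+]=O
Why: Ozonolysis (Criegee mechanism) cleaves the only remaining alkene and PPh3 reduces the ozonide to the aldehyde; epoxide, primary alcohol and both stereocentres are untouched, and the trans-epoxide prevents lactol formation.

Step 3
Reactants: 5 but-2-yn-1-ol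
Product: 7 (2Z)-3-iodobut-2-en-1-ol, via cyclic vinylalanate 6 (not isolated)
Conditions: NaAlH2(OCH2CH2OMe)2, THF, 0 °C → rt; then I2, THF, −78 °C
Reagents that add atoms: iodine II
Why: Hydroxyl-directed trans-hydroalumination puts hydride on C2 and aluminium on C3 in a five-membered alanate, and iodinolysis with retention gives the Z-alkenyl iodide; this fixes the 9Z geometry of the target.

Step 4
Reactants: 7 (2Z)-3-iodobut-2-en-1-ol
Product: 8 (2Z)-3-iodobut-2-enal
Conditions: MnO2, CH2Cl2, rt, dark; used at once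
Reagents that add atoms: none
Why: Allylic alcohol oxidation with MnO2 is neutral and heterogeneous, so the Z-iodo enal forms without Z/E isomerisation or loss of iodide.

Step 5
Reactants: 8 (2Z)-3-iodobut-2-enal and 9 prop-2-yn-1-yl acetate
Product: 11 (4S,5Z)-4-hydroxy-6-iodohept-5-en-2-yn-1-yl acetate, via alkynylzinc 10 (not isolated)
Conditions: 9 (3 equiv), Me2Zn (3 equiv), (R,R)-ProPhenol (20 mol %), Ph3P=O (40 mol %), toluene, 0 °C, 1 h; then 8, 4 °C
Reagents that add atoms: none
Why: ProPhenol dinuclear zinc alkynylation, a method suited to α,β-unsaturated aldehydes; one zinc binds the enal and the other delivers the alkynyl group to one face, giving the (S)-carbinol (C8), and alkynylzincs leave the acetate and the C–I bond alone.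

Step 6
Reactants: 11 (4S,5Z)-4-hydroxy-6-iodohept-5-en-2-yn-1-yl acetate and 12 tiglic acid [(2E)-2-methylbut-2-enoic acid]
Product: 13 (4S,5Z)-1-(acetyloxy)-6-iodohept-5-en-2-yn-4-yl (2E)-2-methylbut-2-enoate
Conditions: EDC·HCl, DMAP (cat.), CH2Cl2, 0 °C → rt
Reagents that add atoms: none
Why: Steglich esterification of the secondary propargylic alcohol; no stereocentre is touched and the thermodynamically favoured E (tiglate) geometry is kept.

Step 7
Reactants: 4 3-[(2R,3R)-3-(hydroxymethyl)-2-methyloxiran-2-yl]propanal and 13 (4S,5Z)-1-(acetyloxy)-6-iodohept-5-en-2-yn-4-yl (2E)-2-methylbut-2-enoate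
Product: 14 (4S,5Z,7S)-1-(acetyloxy)-7-hydroxy-9-[(2R,3R)-3-(hydroxymethyl)-2-methyloxiran-2-yl]-6-methylnon-5-en-2-yn-4-yl (2E)-2-methylbut-2-enoate
Conditions: CrCl2 (4 equiv), (R)-N-[2-(4-isopropyl-4,5-dihydro-1,3-oxazol-2-yl)-6-methylphenyl]methanesulfonamide (4.4 equiv), Et3N (4.4 equiv), NiCl2 (10 mol %), THF, rt
Reagents that add atoms: none
Why: Nozaki–Hiyama–Kishi alkenylation; the C–I bond adds to zerovalent nickel, the alkenyl group passes to trivalent chromium with retention of the Z geometry and adds only to the aldehyde (esters, alkyne, epoxide and the free hydroxyl are tolerated), while the chromium-bound oxazoline–sulfonamide ligand selects the aldehyde face and sets C1 (7S in 14).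

Step 8
Reactants: 14 (4S,5Z,7S)-1-(acetyloxy)-7-hydroxy-9-[(2R,3R)-3-(hydroxymethyl)-2-methyloxiran-2-yl]-6-methylnon-5-en-2-yn-4-yl (2E)-2-methylbut-2-enoate
Product: 15 (4S,5Z,7S)-1-(acetyloxy)-9-[(2R,3S)-3-formyl-2-methyloxiran-2-yl]-7-hydroxy-6-methylnon-5-en-2-yn-4-yl (2E)-2-methylbut-2-enoate
Conditions: TEMPO (10 mol %), PhI(OAc)2 (1.1 equiv), CH2Cl2/pH 7 phosphate buffer, 0 °C → rt; used crude
Reagents that add atoms: none
Why: Oxoammonium (TEMPO) oxidation takes the unhindered primary alcohol far faster than the hindered secondary allylic C1 hydroxyl, and the buffered conditions keep the epoxy aldehyde, the acid-sensitive epoxy alcohol motif and all stereocentres intact (the descriptor at the formyl-bearing carbon changes from R to S by priority only).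

Step 9
Reactants: 15 (4S,5Z,7S)-1-(acetyloxy)-9-[(2R,3S)-3-formyl-2-methyloxiran-2-yl]-7-hydroxy-6-methylnon-5-en-2-yn-4-yl (2E)-2-methylbut-2-enoate
Product: 17 target CNP0222387.1 [(1S,4R,5R,6S,8S,9Z)-13-acetoxy-4,5-epoxy-1-hydroxy-8-[(2E)-2-methylbut-2-enoyloxy]germacra-7(11),9-dien-12,6-olide], via oxanickelacycle 16 (not isolated)
Conditions: Ni(cod)2 (1.2 equiv), IPr [1,3-bis(2,6-diisopropylphenyl)imidazol-2-ylidene] (1.2 equiv), toluene, rt, 15 added by syringe pump to 2 mM; then CO (1 atm), rt
Reagents that add atoms: carbon monoxide [C-]#[O+]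
Why: Proposed new method: zerovalent nickel carrying the bulky carbene IPr binds the alkyne and the activated α,β-epoxy aldehyde of 15 and undergoes oxidative cyclisation with C6–C7 bond formation at the alkyne carbon that bears the larger (tether) substituent, closing the ten-membered carbocycle as oxanickelacyclopentene 16; CO then inserts into the Ni–C11 bond and acyl–oxygen reductive elimination closes the butenolide, so both rings form in one flask; C6 is set because the tethered C7 is expected to reach the aldehyde only anti to the epoxide C–O bond with C=O eclipsing C5–H (formyl H, not the nickel-bound oxygen, next to the C4 methyl), which gives 6S with H5/H6 anti; the closest known reaction types are the nickel/carbene oxidative cyclisation of ynals used in reductive macrocyclisations and the hetero-Pauson–Khand [2+2+1] of ynals with CO, including carbonylation of aza- and oxanickelacycles to lactams and lactones.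

**Compound list**
1 | geraniol, (2E)-3,7-dimethylocta-2,6-dien-1-ol | CC(C)=CCC/C(C)=C/CO | starting material
2 | (2R,3R)-2,3-epoxygeraniol | CC(C)=CCC[C@@]1(C)O[C@@H]1CO | intermediate
3 | secondary ozonide, [(2R,3R)-3-[2-(5,5-dimethyl-1,2,4-trioxolan-3-yl)ethyl]-3-methyloxiran-2-yl]methanol (epimers at the trioxolane carbon) | CC1(C)OOC(CC[C@@]2(C)O[C@@H]2CO)O1 | intermediate (not isolated)
4 | 3-[(2R,3R)-3-(hydroxymethyl)-2-methyloxiran-2-yl]propanal | O=CCC[C@@]1(C)O[C@@H]1CO | intermediate
5 | but-2-yn-1-ol | CC#CCO | starting material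
6 | cyclic vinylalanate, sodium 2,2-bis(2-methoxyethoxy)-3-methyl-2,5-dihydro-1,2-oxaaluminol-2-uide | CC1=CCO[Al-]1(OCCOC)OCCOC.[Na+] | intermediate (not isolated)
7 | (2Z)-3-iodobut-2-en-1-ol | C/C(I)=C/CO | intermediate
8 | (2Z)-3-iodobut-2-enal | C/C(I)=C/C=O | intermediate
9 | prop-2-yn-1-yl acetate | CC(=O)OCC#C | starting material
10 | alkynylzinc, [3-(acetyloxy)prop-1-yn-1-yl](methyl)zinc | C[Zn]C#CCOC(C)=O | intermediate (not isolated)
11 | (4S,5Z)-4-hydroxy-6-iodohept-5-en-2-yn-1-yl acetate | CC(=O)OCC#C[C@@H](O)/C=C(/C)I | intermediate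
12 | tiglic acid, (2E)-2-methylbut-2-enoic acid | C/C=C(\C)C(=O)O | starting material
13 | (4S,5Z)-1-(acetyloxy)-6-iodohept-5-en-2-yn-4-yl (2E)-2-methylbut-2-enoate | C/C=C(\C)C(=O)O[C@H](C#CCOC(C)=O)/C=C(/C)I | intermediate
14 | (4S,5Z,7S)-1-(acetyloxy)-7-hydroxy-9-[(2R,3R)-3-(hydroxymethyl)-2-methyloxiran-2-yl]-6-methylnon-5-en-2-yn-4-yl (2E)-2-methylbut-2-enoate | C/C=C(\C)C(=O)O[C@H](C#CCOC(C)=O)/C=C(/C)[C@@H](O)CC[C@@]1(C)O[C@@H]1CO | intermediate
15 | (4S,5Z,7S)-1-(acetyloxy)-9-[(2R,3S)-3-formyl-2-methyloxiran-2-yl]-7-hydroxy-6-methylnon-5-en-2-yn-4-yl (2E)-2-methylbut-2-enoate | C/C=C(\C)C(=O)O[C@H](C#CCOC(C)=O)/C=C(/C)[C@@H](O)CC[C@@]1(C)O[C@@H]1C=O | intermediate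
16 | oxanickelacyclopentene: closed ten-membered ring with Ni(IPr) bonded to O6 and C11 | C/C=C(\C)C(=O)O[C@H]1/C=C(/C)[C@@H](O)CC[C@@]2(C)O[C@@H]2[C@H]2O[Ni](=C3N(c4c(C(C)C)cccc4C(C)C)C=CN3c3c(C(C)C)cccc3C(C)C)C(COC(C)=O)=C12 | intermediate (not isolated)
17 | CNP0222387.1, (1S,4R,5R,6S,8S,9Z)-13-acetoxy-4,5-epoxy-1-hydroxy-8-[(2E)-2-methylbut-2-enoyloxy]germacra-7(11),9-dien-12,6-olide | C/C=C(\C)C(=O)O[C@H]1/C=C(/C)[C@@H](O)CC[C@@]2(C)O[C@@H]2[C@H]2OC(=O)C(COC(C)=O)=C12 | target

**Totals**
Total step count: 9. Longest linear sequence: 7 steps (but-2-yn-1-ol to target, steps 3–9); geraniol enters after 2 steps.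

**Steps most likely to fail, with fallbacks**

Step 9 is the weakest step. Zerovalent nickel may ionise the propargylic acetate or the allylic/propargylic tiglate, or open the epoxy aldehyde reductively. CO may bind nickel before the metallacycle has closed. The free C1 hydroxyl may protonate the Ni–C bond, and the C6 epimer may form. The fallback sets out from 15 and comes back at 17 by separating the two ring closures. The nickelacycle 16 is formed as in step 9 but quenched with I2 at −78 °C instead of CO. This gives the macrocyclic alkenyl iodide (1S,4R,5R,6S,7(11)E,8S,9Z)-13-acetoxy-4,5-epoxy-1,6-dihydroxy-11-iodo-8-[(2E)-2-methylbut-2-enoyloxy]-12-norgermacra-7(11),9-diene F1. The butenolide is then closed by palladium-catalysed carbonylative lactonisation of this γ-hydroxy alkenyl iodide (PdCl2(PPh3)2, CO 1 atm, K2CO3, THF, rt) to give 17.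

Step 7 is the second risk. The level and sense of induction at C1 on a polyfunctional aldehyde with a free hydroxyl are uncertain. The alkenylchromium may lose the γ-tiglate to give an allene. The new C1 alkoxide may attack the epoxide under chromium Lewis acidity. The fallback sets out from 4 and 13 and comes back at 14, and sets C1 by reduction instead of by C–C bond formation. Ligand-free coupling (CrCl2, NiCl2 cat., DMSO, rt) gives the C7-epimeric mixture (4S,5Z,7RS)-1-(acetyloxy)-7-hydroxy-9-[(2R,3R)-3-(hydroxymethyl)-2-methyloxiran-2-yl]-6-methylnon-5-en-2-yn-4-yl (2E)-2-methylbut-2-enoate F2. MnO2 (CH2Cl2, rt) oxidises only the allylic hydroxyl to the enone (4S,5Z)-1-(acetyloxy)-9-[(2R,3R)-3-(hydroxymethyl)-2-methyloxiran-2-yl]-6-methyl-7-oxonon-5-en-2-yn-4-yl (2E)-2-methylbut-2-enoate F3. Corey–Bakshi–Shibata reduction with (R)-Me-CBS and catecholborane (toluene, −78 °C) then gives 14; the α-methyl alkenyl group acts as the large substituent, so the (S)-carbinol results.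

Step 5 is the third risk. Zincation of propargyl acetate may be slow, the β-iodo enal may give a modest ee, and acetyl transfer to the product alkoxide is possible. The fallback sets out from 8 and 9 and comes back at 11 by oxidation and asymmetric reduction instead of asymmetric addition. Uncatalysed Me2Zn-mediated alkynylation (toluene, rt) gives racemic (5Z)-4-hydroxy-6-iodohept-5-en-2-yn-1-yl acetate F4. MnO2 (CH2Cl2, rt) gives the ynone (5Z)-6-iodo-4-oxohept-5-en-2-yn-1-yl acetate F5. Reduction with (S)-Me-CBS and catecholborane (−78 °C), with alkenyl as the large and alkynyl as the small group, returns (S)-configured 11.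

**Further compounds**
F1 | step 9 | (1S,4R,5R,6S,7(11)E,8S,9Z)-13-acetoxy-4,5-epoxy-1,6-dihydroxy-11-iodo-8-[(2E)-2-methylbut-2-enoyloxy]-12-norgermacra-7(11),9-diene | C/C=C(\C)C(=O)O[C@H]1/C=C(/C)[C@@H](O)CC[C@@]2(C)O[C@@H]2[C@@H](O)/C1=C(\I)COC(C)=O
F2 | step 7 | (4S,5Z,7RS)-1-(acetyloxy)-7-hydroxy-9-[(2R,3R)-3-(hydroxymethyl)-2-methyloxiran-2-yl]-6-methylnon-5-en-2-yn-4-yl (2E)-2-methylbut-2-enoate (C7-epimer mixture of 14) | C/C=C(\C)C(=O)O[C@H](C#CCOC(C)=O)/C=C(/C)C(O)CC[C@@]1(C)O[C@@H]1CO
F3 | step 7 | (4S,5Z)-1-(acetyloxy)-9-[(2R,3R)-3-(hydroxymethyl)-2-methyloxiran-2-yl]-6-methyl-7-oxonon-5-en-2-yn-4-yl (2E)-2-methylbut-2-enoate | C/C=C(\C)C(=O)O[C@H](C#CCOC(C)=O)/C=C(/C)C(=O)CC[C@@]1(C)O[C@@H]1CO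
F4 | step 5 | racemic (5Z)-4-hydroxy-6-iodohept-5-en-2-yn-1-yl acetate | CC(=O)OCC#CC(O)/C=C(/C)I
F5 | step 5 | (5Z)-6-iodo-4-oxohept-5-en-2-yn-1-yl acetate | CC(=O)OCC#CC(=O)/C=C(/C)I
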